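The readings are calculated for an exercise; scatter was added.

A power of 0.651, read off the earlier runs, describes target against time. On logarithmic axes between 2.50 min and 5.00 min, the spring, summer and dawn runs give slopes of 0.663, 0.943 and 0.348, and their mean is the time power, the gain in log target per gain in log time. A power of one is a straight line; below one, target bends away from it. The readings scatter by 0.3 percentage points, so the three slopes differ partly by noise, and the mean is what is carried.

| flask | substrate | reagent in the second phase | remark | time | volume of the second phase over the first |
|---|---|---|---|---|---|
| spring | 0.0085 M | 1 equiv | run made earlier |  |  |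
| summer | 0.013 M | 1 equiv | run made earlier |  |  |
| dawn | 0.017 M | 0.50 equiv | run made earlier |  |  |
| flask | 0.017 M | 1.00 equiv |  | 5.0 min | 2.0 |

- spring (time / min: target / %, substrate / %): 0.833: 0.6, 98.7; 1.50: 0.8, 98.0; 2.50: 2.4, 97.3; 3.00: 2.4, 95.7; 4.00: 3.5, 95.2; 5.00: 3.8, 93.6
- summer (time / min: target / %, substrate / %): 0.833: 1.0, 98.6; 1.50: 1.5, 97.7; 2.50: 2.6, 95.3; 3.00: 3.4, 94.8; 4.00: 4.2, 92.5; 5.00: 5.0, 90.6
- dawn (time / min: target / %, substrate / %): 0.417: 0.2, 99.8; 0.833: 0.5, 99.1; 1.33: 1.0, 98.4; 2.50: 2.2, 96.6; 5.00: 2.8, 92.9

(each reading ± 0.3 percentage points)

- in the second phase: reagent in the second phase; everything else is in the first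
- charges count per volume of the first phase; a concentration in a rate is the amount of a species over the volume of its own phase; every rate counts per litre of the first phase
- the analysis behind the earlier runs scatters by 0.3 percentage points, standard deviation
- the earlier runs hold the two phases in the same ratio of volumes as the flask asked about

- gamma: doubling the transfer coefficient of the reagent in the second phase, all else as stated
- zeta: doubling the amount of reagent in the second phase, all else as stated

- target at 5.0 min, in percent of the substrate charged
- the change that raises the amount of target at 5.0 min, in percent of the substrate charged most ("none" if none brings more than 2 percentage points) (gamma / zeta / none)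
- amount of target at 5.0 min, in percent of the substrate charged, after zeta

The dawn run holds the flask's substrate and half its reagent, so a first estimate doubles its 2.8% to 5.60%. But the bend may run with the reagent. If every step ran on a clock of reagent times time, doubling the reagent would act like doubling the time. The factor would then be 1.57, giving 4.40%. Yet target rises from spring to summer, 5.0% against 3.8%, as both charges rise. The flask holds more of both than the summer run, so it should stand above 5.0%, and 5.60% is kept.

For zeta the two factors span 8.79% to 11.2%. The lower figure is the one to commit to, since the power 0.651 stands below one. Even so, it gains 3.2 points, more than 2 points. Against gamma, the dawn run holds the spring run's reagent and twice its substrate, and its amount of target at 2.50 min is 1.83 times the spring run's. Passage between the phases therefore looks like no rate-limiting step, and gamma should bring little.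

The forecast gives 6.3%, zeta and 11.5%: “The rate depends on substrate, so transfer is not limiting”.

The flask gives 5.46%. Zeta is best, adding 3.4 points to reach 8.83%, while gamma adds 0.049 points.

    substrate + reagent in the reaction phase → target (k = 0.120 M⁻¹ s⁻¹)
    substrate + target → side product (k = 0.180 M⁻¹ s⁻¹)
    reagent in the reaction phase ⇌ reagent in the second phase, rate k3*([reagent in the reaction phase] - [reagent in the second phase]/K3) per volume of the first phase (partition coefficient = 2.20, kL = 0.120 s⁻¹)
    reagent in the reaction phase + target → over-reaction product (k = 0.190 M⁻¹ s⁻¹)
    reagent in the reaction phase + target → over-reacted product (k = 0.290 M⁻¹ s⁻¹)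

In the flask, target from 2.50 min to 5.00 min has a time power of 0.550, and zeta's doubling shows a power of 0.694, beside the carried 0.651. The neighbouring flask is the same flask left until 8.0 min. The carried power takes 5.46% to 7.41% there. The neighbouring flask holds 6.20%, lower by 1.2 points, and its target's time power from 5.0 min to 8.0 min is 0.270.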